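**Plan**

- The target is robinetinidol-(4β→8)-epigallocatechin. Retrosynthesis: the lower C3–OH goes back to C3–B; the lower pyran ring is then cut at O1–C2 and C3–C4 (hetero-Diels–Alder); the interflavan C4–C8 bond is then cut to a C4 ketone plus a lithiated phloroglucinol ether.
- Enabling feature: in the lower unit, O1 sits on C8a of ring A, ortho to C4a, which carries the C4 methylene. O1–C8a=C4a–C4 is the retron of an ortho-quinone methide, and the cis C2-aryl/C3-hydroxyl pair is the imprint of a (Z)-alkene.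
- Forward: the upper chroman (rings A, C, B) comes intact from (+)-dihydrorobinetin. The lower ring A is attached to C4 by aryllithium addition and ionic deoxygenation. Ortho-formylation and reduction give a salicyl alcohol. The lower pyran ring is closed last by cycloaddition with a (Z)-styrylboronate, followed by C–B oxidation and hydrogenolysis.
- Stereochemistry: upper C2/C3 from the chiral pool; upper C4 by hydride delivery anti to the 3-silyloxy group; lower C2/C3 cis from the alkene geometry, absolute sense from a chiral phosphoric acid; C–B to C–O with retention.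

Key step: step 11

Assumption: natural (2R,3R)-(+)-dihydrorobinetin is purchased, and the phosphoric acid enantiomer that leads to 17 in step 11 is assigned by a test reaction.

**Route**

Step 1
Reactants: 1 (+)-dihydrorobinetin
Product: 2 (2R,3R)-7-(benzyloxy)-3-hydroxy-2-[3,4,5-tris(benzyloxy)phenyl]chroman-4-one
Conditions: BnBr, K2CO3, DMF, rt, argon
Reagents that add atoms: benzyl bromide, BrCc1ccccc1
Why: Williamson etherification, in which the four phenols are alkylated by the mild carbonate base while the ketol hydroxyl is not, and room temperature should leave the C2/C3 stereocentres of the dihydroflavonol untouched.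

Step 2
Reactants: 2 tetra-O-benzyl dihydrorobinetin
Product: 3 (2R,3R)-7-(benzyloxy)-3-[(tert-butyldimethylsilyl)oxy]-2-[3,4,5-tris(benzyloxy)phenyl]chroman-4-one
Conditions: TBSOTf, 2,6-lutidine, CH2Cl2, 0 °C
Reagents that add atoms: tert-butyldimethylsilyl trifluoromethanesulfonate, CC(C)(C)[Si](C)(C)OS(=O)(=O)C(F)(F)F
Why: Silylation of the secondary ketol hydroxyl with a silyl triflate and a hindered base avoids strong base and places on O-3 the bulky group that later steers hydride delivery.

Step 3
Reactants: 4 3,5-bis(benzyloxy)phenol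
Product: 5 1,3-bis(benzyloxy)-5-(methoxymethoxy)benzene
Conditions: MOMCl, iPr2NEt, CH2Cl2, 0 °C to rt
Reagents that add atoms: chloromethyl methyl ether, COCCl
Why: O-Alkylation of the phenol gives the MOM ether, which marks the future O1 oxygen and is the strongest directing group on the ring for ortho-lithiation.

Step 4
Reactants: 5 MOM ether (1.6 equiv); 3 silylated ketone
Product: 7 tertiary carbinol (2R,3R,4R)-4-[2,4-bis(benzyloxy)-6-(methoxymethoxy)phenyl]-7-(benzyloxy)-3-[(tert-butyldimethylsilyl)oxy]-2-[3,4,5-tris(benzyloxy)phenyl]chroman-4-ol, via aryllithium 6 (not isolated)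
Conditions: nBuLi, THF, 0 °C; then 3, THF, −78 °C; H2O quench
Reagents that add atoms: none
Why: Directed ortho-metalation at the carbon flanked by OMOM and OBn gives 6, whose 1,2-addition to the ketone at low temperature (expected to outrun enolisation of the α-silyloxy ketone) forms the C4–aryl bond, and the carbinol configuration is of no consequence because C4 is ionised in step 5.

Step 5
Reactants: 7 tertiary carbinol
Product: 9 (2R,3S,4R)-4-[2,4-bis(benzyloxy)-6-(methoxymethoxy)phenyl]-7-(benzyloxy)-3-[(tert-butyldimethylsilyl)oxy]-2-[3,4,5-tris(benzyloxy)phenyl]chromane, via benzylic cation 8 (not isolated)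
Conditions: nBu3SnH, CF3CO2H, CH2Cl2, 0 °C
Reagents that add atoms: none
Why: Ionic deoxygenation, in which the acid ionises the doubly benzylic tertiary alcohol to cation 8 and nBu3SnH should deliver hydride to the face anti to the adjacent bulky 3-silyloxy group, leaving the aryl ring cis to O-3 (4β, 4R).

Step 6
Reactants: 9 4β-aryl flavan
Product: 10 (2R,3S,4R)-4-[2,4-bis(benzyloxy)-6-hydroxyphenyl]-7-(benzyloxy)-2-[3,4,5-tris(benzyloxy)phenyl]chroman-3-ol
Conditions: HCl (1.25 M in MeOH), THF, 40 °C
Reagents that add atoms: none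
Why: Acid-catalysed transacetalisation and desilylation in methanol remove the MOM and TBS groups in one operation, while the benzyl ethers and the acid-stable C4–aryl bond of the 5-deoxy flavan should survive.

Step 7
Reactants: 10 phenol
Product: 11 4,6-bis(benzyloxy)-2-hydroxy-3-{(2R,3S,4R)-7-(benzyloxy)-3-hydroxy-2-[3,4,5-tris(benzyloxy)phenyl]chroman-4-yl}benzaldehyde
Conditions: MgCl2, Et3N, paraformaldehyde, MeCN, reflux
Reagents that add atoms: formaldehyde (used as paraformaldehyde), C=O
Why: Casnati–Skattebøl ortho-formylation, in which the phenoxide bound to MgCl2 delivers formaldehyde only to the free position ortho to the phenol oxygen (the future C4a) and a second formaldehyde oxidises the hydroxymethyl intermediate to the aldehyde by hydride transfer.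

Step 8
Reactants: 11 salicylaldehyde
Product: 12 (2R,3S,4R)-4-[2,4-bis(benzyloxy)-6-hydroxy-5-(hydroxymethyl)phenyl]-7-(benzyloxy)-2-[3,4,5-tris(benzyloxy)phenyl]chroman-3-ol
Conditions: NaBH4, THF/MeOH, −20 °C; neutral work-up, used at once
Reagents that add atoms: none
Why: NaBH4 reduction of the aldehyde at low temperature gives the salicyl alcohol, the precursor of the ortho-quinone methide, and the low temperature should prevent over-reduction to the methyl compound.

Step 9
Reactants: 13 3,4,5-tris(benzyloxy)benzaldehyde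
Product: 14 1,2,3-tris(benzyloxy)-5-ethynylbenzene
Conditions: dimethyl (1-diazo-2-oxopropyl)phosphonate, K2CO3, MeOH/THF, rt
Reagents that add atoms: dimethyl (1-diazo-2-oxopropyl)phosphonate, CC(=O)C(=[N+]=[N-])P(=O)(OC)OC
Why: Ohira–Bestmann homologation converts the aldehyde into the terminal alkyne under mild basic conditions that leave the benzyl ethers alone.

Step 10
Reactants: 14 aryl alkyne
Product: 15 2-{(Z)-2-[3,4,5-tris(benzyloxy)phenyl]ethenyl}-4,4,5,5-tetramethyl-1,3,2-dioxaborolane
Conditions: pinacolborane, [Rh(cod)Cl]2 (cat.), P(iPr)3, Et3N, cyclohexane, rt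
Reagents that add atoms: pinacolborane, B1OC(C)(C)C(C)(C)O1
Why: Formal trans-hydroboration of a terminal alkyne catalysed by [Rh(cod)Cl]2 and P(iPr)3 (through a metal vinylidene) places boron on the terminal carbon cis to the aryl group, which gives the (Z)-alkenylboronate.

Step 11
Reactants: 12 salicyl alcohol; 15 (Z)-styrylboronate (3 equiv, excess recovered)
Product: 17 7,3',4',5'-tetra-O-benzylrobinetinidol-(4β→8)-[(2S,3R)-5,7-bis(benzyloxy)-3-(4,4,5,5-tetramethyl-1,3,2-dioxaborolan-2-yl)-2-(3,4,5-tris(benzyloxy)phenyl)chromane] (boron cis to the C2 aryl), via ortho-quinone methide 16 (not isolated)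
Conditions: the appropriate enantiomer of 3,3'-bis(2,4,6-triisopropylphenyl)-1,1'-binaphthyl-2,2'-diyl hydrogen phosphate (10 mol %), 5 Å molecular sieves, toluene, 40 °C, slow addition of 12
Reagents that add atoms: none
Why: Proposed new method: the phosphoric acid dehydrates the electron-rich salicyl alcohol 12 (ionisation is pushed by O1 and the two benzyloxy groups) to the ortho-quinone methide 16, which reacts as an electron-poor 1-oxadiene with the styrene-type boronate 15 in an inverse-electron-demand hetero-Diels–Alder reaction, the closest known reaction types being chiral-phosphoric-acid-catalysed [4+2] cycloadditions of in situ ortho-quinone methides with styrenes and thermal additions of phloroglucinol-derived ortho-quinone methides to unactivated alkenes. The pyran ring is closed by this [4+2] cycloaddition, concerted but asynchronous (C4–C3 bonding leads, O1–C2 follows inside the hydrogen-bonded complex), so that O1–C2 and C3–C4 are made together. C2 and C3 are created at once: their cis relation is the Z geometry of 15 carried over suprafacially, and their absolute sense should be set by the chiral phosphate held on the O1 oxygen, which shields one face of 16 and lets the alkene add to the other with the ring B aryl endo (catalyst control, because the remote upper unit biases the faces only weakly). Regioselectivity needs the methide carbon to bond to the boron-bearing carbon, and the substrate pair secures it: positive charge then builds on the benzylic carbon, stabilised by the trialkoxyphenyl ring and the β C–B bond, whereas an enol ether would add the other way round. The ring can close only through the one free phenol oxygen (the other two ring A oxygens are benzyl ethers), which fixes the 4→8 rather than the 4→6 constitution, and the pinacol ester, unlike acyclic boronates, should not form the phenoxide ate complex that leads to alkenyl transfer. The C–B bond is the masked 3-hydroxyl, revealed with retention in step 12.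

Step 12
Reactants: 17 boryl flavan
Product: 18 7,3',4',5'-tetra-O-benzylrobinetinidol-(4β→8)-5,7,3',4',5'-penta-O-benzyl-epigallocatechin (nona-O-benzyl ether of the target)
Conditions: H2O2 (30% aq), NaOH, THF, 0 °C
Reagents that add atoms: hydrogen peroxide, OO
Why: Oxidation of the C–B bond by hydroperoxide goes by 1,2-migration of carbon from boron to oxygen with retention, so the 3-hydroxyl appears cis to the C2 aryl group (2R,3R).

Step 13
Reactants: 18 nona-O-benzyl ether
Product: 19 robinetinidol-(4β→8)-epigallocatechin (CNP0275321.4)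
Conditions: H2 (1 atm), Pd(OH)2/C, THF/MeOH, rt; filtration and evaporation under argon
Reagents that add atoms: none
Why: Hydrogenolysis cleaves all nine benzyl ethers over Pd(OH)2/C, should not open the chroman rings, and touches no stereocentre.

**Compound list**

1 | (+)-dihydrorobinetin, (2R,3R)-3,7-dihydroxy-2-(3,4,5-trihydroxyphenyl)chroman-4-one | Oc1ccc2c(c1)O[C@H](c1cc(O)c(O)c(O)c1)[C@@H](O)C2=O | starting material

2 | (2R,3R)-7-(benzyloxy)-3-hydroxy-2-[3,4,5-tris(benzyloxy)phenyl]chroman-4-one | C(c1ccccc1)Oc1ccc2c(c1)O[C@H](c1cc(OCc3ccccc3)c(OCc3ccccc3)c(OCc3ccccc3)c1)[C@@H](O)C2=O | intermediate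

3 | (2R,3R)-7-(benzyloxy)-3-[(tert-butyldimethylsilyl)oxy]-2-[3,4,5-tris(benzyloxy)phenyl]chroman-4-one | C(c1ccccc1)Oc1ccc2c(c1)O[C@H](c1cc(OCc3ccccc3)c(OCc3ccccc3)c(OCc3ccccc3)c1)[C@@H](O[Si](C)(C)C(C)(C)C)C2=O | intermediate

4 | 3,5-bis(benzyloxy)phenol | Oc1cc(OCc2ccccc2)cc(OCc2ccccc2)c1 | starting material

5 | 1,3-bis(benzyloxy)-5-(methoxymethoxy)benzene | COCOc1cc(OCc2ccccc2)cc(OCc2ccccc2)c1 | intermediate

6 | [2,4-bis(benzyloxy)-6-(methoxymethoxy)phenyl]lithium | [Li]c1c(OCc2ccccc2)cc(OCc2ccccc2)cc1OCOC | intermediate (not isolated)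

7 | (2R,3R,4R)-4-[2,4-bis(benzyloxy)-6-(methoxymethoxy)phenyl]-7-(benzyloxy)-3-[(tert-butyldimethylsilyl)oxy]-2-[3,4,5-tris(benzyloxy)phenyl]chroman-4-ol (aryl trans to the 3-silyloxy group) | C(c1ccccc1)Oc1ccc2c(c1)O[C@H](c1cc(OCc3ccccc3)c(OCc3ccccc3)c(OCc3ccccc3)c1)[C@@H](O[Si](C)(C)C(C)(C)C)[C@]2(O)c1c(OCc3ccccc3)cc(OCc3ccccc3)cc1OCOC | intermediate

8 | C4 benzylic cation from 7 (4-aryl-chroman-4-ylium, C2 and C3 unchanged) | C(c1ccccc1)Oc1ccc2c(c1)O[C@H](c1cc(OCc3ccccc3)c(OCc3ccccc3)c(OCc3ccccc3)c1)[C@@H](O[Si](C)(C)C(C)(C)C)[C+]2c1c(OCc3ccccc3)cc(OCc3ccccc3)cc1OCOC | intermediate (not isolated)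

9 | (2R,3S,4R)-4-[2,4-bis(benzyloxy)-6-(methoxymethoxy)phenyl]-7-(benzyloxy)-3-[(tert-butyldimethylsilyl)oxy]-2-[3,4,5-tris(benzyloxy)phenyl]chromane (4β-aryl, 2,3-trans-3,4-cis) | C(c1ccccc1)Oc1ccc2c(c1)O[C@H](c1cc(OCc3ccccc3)c(OCc3ccccc3)c(OCc3ccccc3)c1)[C@@H](O[Si](C)(C)C(C)(C)C)[C@H]2c1c(OCc3ccccc3)cc(OCc3ccccc3)cc1OCOC | intermediate

10 | (2R,3S,4R)-4-[2,4-bis(benzyloxy)-6-hydroxyphenyl]-7-(benzyloxy)-2-[3,4,5-tris(benzyloxy)phenyl]chroman-3-ol | C(c1ccccc1)Oc1ccc2c(c1)O[C@H](c1cc(OCc3ccccc3)c(OCc3ccccc3)c(OCc3ccccc3)c1)[C@@H](O)[C@H]2c1c(OCc3ccccc3)cc(OCc3ccccc3)cc1O | intermediate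

11 | 4,6-bis(benzyloxy)-2-hydroxy-3-{(2R,3S,4R)-7-(benzyloxy)-3-hydroxy-2-[3,4,5-tris(benzyloxy)phenyl]chroman-4-yl}benzaldehyde | C(c1ccccc1)Oc1ccc2c(c1)O[C@H](c1cc(OCc3ccccc3)c(OCc3ccccc3)c(OCc3ccccc3)c1)[C@@H](O)[C@H]2c1c(OCc3ccccc3)cc(OCc3ccccc3)c(C=O)c1O | intermediate

12 | (2R,3S,4R)-4-[2,4-bis(benzyloxy)-6-hydroxy-5-(hydroxymethyl)phenyl]-7-(benzyloxy)-2-[3,4,5-tris(benzyloxy)phenyl]chroman-3-ol (salicyl alcohol) | C(c1ccccc1)Oc1ccc2c(c1)O[C@H](c1cc(OCc3ccccc3)c(OCc3ccccc3)c(OCc3ccccc3)c1)[C@@H](O)[C@H]2c1c(OCc3ccccc3)cc(OCc3ccccc3)c(CO)c1O | intermediate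

13 | 3,4,5-tris(benzyloxy)benzaldehyde | O=Cc1cc(OCc2ccccc2)c(OCc2ccccc2)c(OCc2ccccc2)c1 | starting material

14 | 1,2,3-tris(benzyloxy)-5-ethynylbenzene | C#Cc1cc(OCc2ccccc2)c(OCc2ccccc2)c(OCc2ccccc2)c1 | intermediate

15 | 2-{(Z)-2-[3,4,5-tris(benzyloxy)phenyl]ethenyl}-4,4,5,5-tetramethyl-1,3,2-dioxaborolane | CC1(C)OB(/C=C\c2cc(OCc3ccccc3)c(OCc3ccccc3)c(OCc3ccccc3)c2)OC1(C)C | intermediate

16 | ortho-quinone methide from 12: 3,5-bis(benzyloxy)-6-methylidene-2-(flavan-4-yl)cyclohexa-2,4-dien-1-one, upper unit as in 12 | C(c1ccccc1)Oc1ccc2c(c1)O[C@H](c1cc(OCc3ccccc3)c(OCc3ccccc3)c(OCc3ccccc3)c1)[C@@H](O)[C@H]2C1=C(OCc3ccccc3)C=C(OCc3ccccc3)C(=C)C1=O | intermediate (not isolated)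

17 | cycloadduct: upper unit as in 12, lower chroman (2S,3R) with the pinacolboryl group at C3 cis to the C2 aryl (same spatial arrangement as 18; descriptors differ because boron changes the CIP order) | C(c1ccccc1)Oc1ccc2c(c1)O[C@H](c1cc(OCc3ccccc3)c(OCc3ccccc3)c(OCc3ccccc3)c1)[C@@H](O)[C@H]2c1c(OCc3ccccc3)cc(OCc3ccccc3)c2c1O[C@H](c1cc(OCc3ccccc3)c(OCc3ccccc3)c(OCc3ccccc3)c1)[C@H](B1OC(C)(C)C(C)(C)O1)C2 | intermediate

18 | nona-O-benzyl ether of the target (upper 2R,3S,4R; lower 2R,3R; both 3-hydroxyls free) | C(c1ccccc1)Oc1ccc2c(c1)O[C@H](c1cc(OCc3ccccc3)c(OCc3ccccc3)c(OCc3ccccc3)c1)[C@@H](O)[C@H]2c1c(OCc3ccccc3)cc(OCc3ccccc3)c2c1O[C@H](c1cc(OCc3ccccc3)c(OCc3ccccc3)c(OCc3ccccc3)c1)[C@H](O)C2 | intermediate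

19 | robinetinidol-(4β→8)-epigallocatechin (upper 2R,3S,4R, 2,3-trans-3,4-cis; lower 2R,3R, 2,3-cis) | Oc1ccc2c(c1)O[C@H](c1cc(O)c(O)c(O)c1)[C@@H](O)[C@H]2c1c(O)cc(O)c2c1O[C@H](c1cc(O)c(O)c(O)c1)[C@H](O)C2 | target

**Step count and risks**

Total steps: 13. Longest linear sequence: 10 steps (1, 2, 4, 5, 6, 7, 8, 11, 12, 13).

Steps most likely to fail:

1. Step 11 (the step labelled as new). What may go wrong:
   - weak or mismatched face selection, which gives the 2,3-cis adduct with the mirror-image lower unit;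
   - leakage into a stepwise cationic path with loss of the Z geometry, which gives the 2,3-trans adduct;
   - transfer of the alkenyl group from boron to the methide carbon without ring closure;
   - self-alkylation of the quinone methide at C6.

   Fallback (known reaction types; the ring is closed by epoxide opening instead of cycloaddition): it sets out from 12 and 15 and comes back at 18. Compound 12 is peracetylated (Ac2O, pyridine, DMAP) to the triacetate F1. Suzuki–Miyaura coupling of its benzylic acetate with 15 (Pd(OAc)2, 1,5-bis(diphenylphosphino)pentane, K3PO4, toluene) should give the (Z)-1,3-diarylpropene F2 with the alkene geometry retained. Shi epoxidation with the glucose-derived N-aryl oxazolidinone ketone for cis-alkenes (D or L enantiomer as required; KHSO5 as the triple salt 2KHSO5·KHSO4·K2SO4, K2CO3 buffer, MeCN/dimethoxymethane/H2O, 0 °C) should give the cis-epoxide F3 under reagent control. Methanolysis of the acetates (K2CO3, MeOH) frees the epoxy phenol F4 (not isolated). Camphorsulfonic acid then closes the pyran ring by 6-endo attack of the phenol at the benzylic epoxide carbon with inversion, which should give 18 with the 2,3-cis arrangement.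

2. Step 5. What may go wrong: hydride delivery to the wrong face of cation 8, which gives the 4α-aryl (3,4-trans) epimer, or loss of H-3 to an enol ether. Fallback: it sets out from 2 and comes back at 10. NaBH4 (EtOH/THF, 0 °C) reduces 2 to the 2,3-trans-3,4-trans diol F5. BF3·OEt2 (CH2Cl2, −30 °C) ionises its benzylic 4-hydroxyl in the presence of excess 4, a Friedel–Crafts arylation of the classical kind for 4-arylflavan-3-ols. This should give both C4 epimers and some para-linked isomer; the ortho-linked 4β isomer is 10 and is separated by chromatography. The detour also bypasses steps 2 to 4 and 6, so it answers a failed addition in step 4 as well.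

3. Step 10. What may go wrong: erosion of the Z selectivity by isomerisation of the kinetic boronate, or dimerisation of the alkyne. Fallback: it sets out from 14 and comes back at 15. Deprotonation (nBuLi, THF, −78 °C) gives the lithium acetylide F6 (not isolated). Borylation with 2-isopropoxy-4,4,5,5-tetramethyl-1,3,2-dioxaborolane, then HCl in ether, gives the alkynylboronate F7. Cis-semihydrogenation (H2, Pd/CaCO3 poisoned with Pb(OAc)2, quinoline) then fixes the Z geometry by syn delivery of hydrogen and should leave the benzyl ethers intact.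

Further compounds

F1 | step 11 | triacetate of 12 (phenol, benzylic and upper 3-O acetates) | C(c1ccccc1)Oc1ccc2c(c1)O[C@H](c1cc(OCc3ccccc3)c(OCc3ccccc3)c(OCc3ccccc3)c1)[C@@H](OC(C)=O)[C@H]2c1c(OCc3ccccc3)cc(OCc3ccccc3)c(COC(C)=O)c1OC(C)=O

F2 | step 11 | (Z)-1,3-diarylpropene (aryl acetate and upper 3-O acetate retained) | C(c1ccccc1)Oc1ccc2c(c1)O[C@H](c1cc(OCc3ccccc3)c(OCc3ccccc3)c(OCc3ccccc3)c1)[C@@H](OC(C)=O)[C@H]2c1c(OCc3ccccc3)cc(OCc3ccccc3)c(C/C=C\c4cc(OCc3ccccc3)c(OCc3ccccc3)c(OCc3ccccc3)c4)c1OC(C)=O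

F3 | step 11 | cis-epoxide of F2 (benzylic carbon S, the other epoxide carbon R) | C(c1ccccc1)Oc1ccc2c(c1)O[C@H](c1cc(OCc3ccccc3)c(OCc3ccccc3)c(OCc3ccccc3)c1)[C@@H](OC(C)=O)[C@H]2c1c(OCc3ccccc3)cc(OCc3ccccc3)c(C[C@H]4O[C@H]4c5cc(OCc3ccccc3)c(OCc3ccccc3)c(OCc3ccccc3)c5)c1OC(C)=O

F4 | step 11 | deacetylated epoxy phenol (not isolated) | C(c1ccccc1)Oc1ccc2c(c1)O[C@H](c1cc(OCc3ccccc3)c(OCc3ccccc3)c(OCc3ccccc3)c1)[C@@H](O)[C@H]2c1c(OCc3ccccc3)cc(OCc3ccccc3)c(C[C@H]4O[C@H]4c5cc(OCc3ccccc3)c(OCc3ccccc3)c(OCc3ccccc3)c5)c1O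

F5 | step 5 | (2R,3S,4R)-7-(benzyloxy)-2-[3,4,5-tris(benzyloxy)phenyl]chromane-3,4-diol (2,3-trans-3,4-trans) | C(c1ccccc1)Oc1ccc2c(c1)O[C@H](c1cc(OCc3ccccc3)c(OCc3ccccc3)c(OCc3ccccc3)c1)[C@@H](O)[C@@H]2O

F6 | step 10 | lithium [3,4,5-tris(benzyloxy)phenyl]acetylide (not isolated) | [Li]C#Cc1cc(OCc2ccccc2)c(OCc2ccccc2)c(OCc2ccccc2)c1

F7 | step 10 | 2-{[3,4,5-tris(benzyloxy)phenyl]ethynyl}-4,4,5,5-tetramethyl-1,3,2-dioxaborolane | CC1(C)OB(C#Cc2cc(OCc3ccccc3)c(OCc3ccccc3)c(OCc3ccccc3)c2)OC1(C)C
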